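Don't reckon the target against the clock. That is the pitfall, since the clock brings in the falling nucleophile. Reckon it against the electrophile left.

| flask | electrophile | nucleophile | free base | temperature | remark | time |
|---|---|---|---|---|---|---|
| summer | 0.54 M | 1.04 M | 2.4 M | −5 °C | run made earlier |  |
| midnight | 1.2 M | 1.04 M | 2.4 M | 10 °C | run made earlier |  |
| eta | 0.80 M | 1.04 M | 2.40 M | 0 °C |  | 25 min |
| beta | 0.80 M | 1.04 M | 2.40 M | 10 °C |  | 25 min |
| delta | 0.80 M | 1.04 M | 2.40 M | 20 °C |  | 25 min |

| run | time / min | target / % | electrophile / % |
|---|---|---|---|
| summer | 6.00 | 4.3 | 96.5 |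
| summer | 12.0 | 6.6 | 92.2 |
| summer | 20.0 | 10.9 | 88.5 |
| summer | 25.0 | 13.1 | 85.2 |
| midnight | 4.00 | 8.3 | 90.4 |
| midnight | 8.00 | 15.4 | 82.4 |
| midnight | 12.0 | 18.3 | 76.7 |
| midnight | 15.0 | 20.1 | 72.7 |

(each reading ± 0.5 percentage points)

- which of the two there is more of at the end, eta (target / over-reaction product)
- which of the two there is more of at the end, beta (target / over-reaction product)
- which of the two there is more of at the end, delta (target / over-reaction product)
- how much target is there at the end, in percent of the electrophile charged: eta
- how much target is there at the end, in percent of the electrophile charged: beta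
- how much target is there at the end, in percent of the electrophile charged: delta



Suppose, as a working assumption, that the nucleophile makes the target from the electrophile and the over-reaction product from the target. Its concentration then stands in both rates and cancels from their ratio, leaving the selectivity factor s, the second rate constant over the first. With a the electrophile left, x = 1 − a the fraction gone, p the target and o the over-reaction product, all as fractions of the electrophile charged:

p = (a^s − a)/(1 − s), and early on o ≈ s·x²/2

The last readings give:

summer: x = 14.8 %, o = 1.70 %, s = 1.55
midnight: x = 27.3 %, o = 7.20 %, s = 1.93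

Eta lies a third of the way from summer to midnight in temperature, so I take s = 1.68 for eta. The nucleophile is not in excess, since midnight holds 1.2 M of electrophile to 1.04 M of nucleophile, and midnight's −ln(a)/t drifts from 0.0252 /min to 0.0213 /min. So no true constant can be read from the electrophile, and I use −ln(a)/t at the last reading as a rough average over each run:

summer 0.00641 /min, midnight 0.0213 /min, eta 0.00956 /min
eta at 25 min: a = 78.8 %

Now the bracket for eta. With no over-reaction, p could reach x = 21.2 %. Midnight's s gives a floor of 16.9 %, and summer's s lowers the ceiling to 17.6 %. That tightening assumes s rises with temperature, which two readings with scatter only suggest. My own figure is 17.4 %.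

The forecast assumes the same second step, “Assuming target + nucleophile → over-product”, with a ratio of about 1.8. It says target, target, over-reaction product for eta, beta and delta, with target 17.5 % (15.5 % to 19.5 %), 25 % (22 % to 29 %) and 25 % (19 % to 35 %). Its eta value lies inside my bracket.

    acid set free + free base ⇌ idle adduct, settled at all times (K = 0.480 /M, ΔH = −12.0 kJ/mol)
    electrophile + nucleophile → acid set free + target (k = 1.80 × 10⁻⁴ /M/s, Ea = 60.0 kJ/mol)
    nucleophile + acid set free ⇌ protonated nucleophile, settled at all times (K = 41.0 /M, ΔH = −7.00 kJ/mol)
    acid set free + free base ⇌ salt of the base (K = 19000 /M, k = 0.0270 /M/s, Ea = 53.0 kJ/mol, ΔH = −74.0 kJ/mol)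
    nucleophile + target → over-reaction product (k = 2.60 × 10⁻⁴ /M/s, Ea = 74.0 kJ/mol)
    (constants at 0 °C)

The flasks give target, target, over-reaction product, with target 18.0 %, 25.3 % and 22.5 %, so the forecast held. Eta's 18.0 % stands slightly above my tightened ceiling. At the asked time in eta, target is made 3.03 times faster than it is used up; a/(s·p) with my s gives 2.60.

The neighbouring flask is eta with 0.62 M of nucleophile. Its temperature keeps s at 1.68, and scaling the constant by the charge gives a = 86.7 %, hence p = 11.8 %. The computed flask holds 86.5 % electrophile and 12.2 % target.

The earlier runs and the new flask are simulated for an exercise, noise included.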